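Ring A is disconnected at C4a–C5 and C8–C8a (tetralone numbering). The feature used is that the C4a=C8a bond shared by rings A and B is the α,β-double bond of a ring B cyclohexenone, whereas the four-carbon arc C5–C6–C7–C8, oxygenated at C6 and C7, corresponds to a butadiene with oxygen on both inner carbons. One Diels–Alder reaction forms two C–C bonds and the carbocycle of ring A. Its precursor is a 2-bromocyclohex-2-enone that already bears the aryl group and both methyl groups in the all-trans, all-equatorial arrangement; bromine activates the dienophile and later leaves as HBr. Because the cycloadduct is only at the enediol oxidation level, one two-electron oxidation is built into the aromatisation.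

Key step: step 7

Assumption: ketone 1 is bought as a catalogue building block, and the lithium amide of the (S,S)-amine is taken to remove the same enantiotopic proton from 1 as from other 4-substituted cyclohexanones (the antipodal amine would be used if the sense were reversed).

Numbering: compounds 1–10 are numbered as cyclohexanones (C1 = carbonyl carbon); 12–15 as tetralones (C1 ketone, C2 and C3 methyl carbons, C4 diaryl methine, ring A the arene, ring B the ketone ring). The descriptor of the aryl-bearing carbon is S in 10, 12 and 13 and R elsewhere only because neighbour priorities change; the center is never inverted.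

Step 1
Reactants: 1 4-(3,4-dimethoxyphenyl)cyclohexan-1-one
Product: 2 (R)-[4-(3,4-dimethoxyphenyl)cyclohex-1-en-1-yl]oxy(trimethyl)silane
Conditions: LiN(CHMePh)2 from (S,S)-bis(1-phenylethyl)amine and nBuLi, LiCl, TMSCl (internal quench), THF, −78 °C
Reagents that add atoms: chlorotrimethylsilane, C[Si](C)(C)Cl
Why: Enantioselective deprotonation of a prochiral 4-substituted cyclohexanone by a C2-symmetric chiral lithium amide with internal silyl quench is an established desymmetrisation in which the base distinguishes the two enantiotopic axial α-hydrogens, so that C4 should become an R-configured stereocenter, any minor enantiomer being removable later by recrystallisation of 5 or 14.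

Step 2
Reactants: 2 (R)-[4-(3,4-dimethoxyphenyl)cyclohex-1-en-1-yl]oxy(trimethyl)silane
Product: 3 (R)-4-(3,4-dimethoxyphenyl)cyclohex-2-en-1-one
Conditions: Pd(OAc)2 (1.05 equiv), MeCN, rt
Reagents that add atoms: none
Why: Saegusa–Ito oxidation, in which divalent palladium adds to C2 of the silyl enol ether and β-hydride elimination from C3 releases the enone and zerovalent palladium under neutral conditions that cannot epimerise the γ-center C4.

Step 3
Reactants: 3 (R)-4-(3,4-dimethoxyphenyl)cyclohex-2-en-1-one
Product: 5 (2R,3S,4R)-4-(3,4-dimethoxyphenyl)-2,3-dimethylcyclohexan-1-one, via lithium enolate 4 (not isolated)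
Conditions: Me2CuLi (from MeLi and CuBr·SMe2), Et2O/THF, −78 → −30 °C; then MeI, DMPU, −30 → 0 °C
Reagents that add atoms: lithium dimethylcuprate, [Li+].C[Cu-]C; iodomethane, CI
Why: Gilman cuprate 1,4-addition to a 4-substituted cyclohexenone should occur anti to the C4 aryl group, and C-methylation of the regiodefined enolate should occur anti to the new C3 methyl (conjugate addition–enolate alkylation), giving the all-equatorial 2,3-trans-3,4-trans ketone to which any C2 epimer converges on base equilibration.

Step 4
Reactants: 5 (2R,3S,4R)-4-(3,4-dimethoxyphenyl)-2,3-dimethylcyclohexan-1-one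
Product: 7 (4R,5S,6R)-4-(3,4-dimethoxyphenyl)-5,6-dimethylcyclohex-2-en-1-one, via kinetic lithium enolate 6 (not isolated)
Conditions: LiN(iPr)2, THF, −78 °C; then PhS(Cl)=NtBu, −78 °C
Reagents that add atoms: none
Why: Kinetic deprotonation at the unsubstituted C6, C-sulfenylation of that enolate by the sulfinimidoyl chloride and syn-elimination of the resulting sulfilimine (one-pot dehydrogenation of ketone enolates) should place the new double bond between C5 and C6, next to the aryl-bearing carbon, without touching the three stereocenters; the ring is then renumbered so that the former C6 and C5 become C2 and C3.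

Step 5
Reactants: 7 (4R,5S,6R)-4-(3,4-dimethoxyphenyl)-5,6-dimethylcyclohex-2-en-1-one
Product: 8 (1R,3R,4S,5R,6R)-5-(3,4-dimethoxyphenyl)-3,4-dimethyl-7-oxabicyclo[4.1.0]heptan-2-one (oxirane anti to the aryl group)
Conditions: H2O2 (30% aq.), NaOH (cat.), MeOH, 0 °C
Reagents that add atoms: hydrogen peroxide, OO
Why: Weitz–Scheffer nucleophilic epoxidation, in which hydroperoxide should add to C3 anti to the neighbouring aryl group and the enolate closes the oxirane on the same face; the oxidant is nucleophilic, so the electron-rich arene is not touched, and both new centers are removed again in step 6.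

Step 6
Reactants: 8 (1R,3R,4S,5R,6R)-5-(3,4-dimethoxyphenyl)-3,4-dimethyl-7-oxabicyclo[4.1.0]heptan-2-one
Product: 10 (4S,5S,6R)-2-bromo-4-(3,4-dimethoxyphenyl)-5,6-dimethylcyclohex-2-en-1-one, via bromohydrin 9 (not isolated)
Conditions: HBr (48% aq.), AcOH, 0 → 40 °C, N2
Reagents that add atoms: hydrogen bromide, Br
Why: Acid-mediated opening of an α,β-epoxy ketone by bromide at the α-carbon with inversion, followed by dehydration of the β-hydroxy ketone, is the classical halohydrin route to 2-halo-enones and delivers bromine as a nucleophile, so that the dimethoxyphenyl ring cannot be brominated.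

Step 7
Reactants: 10 (4S,5S,6R)-2-bromo-4-(3,4-dimethoxyphenyl)-5,6-dimethylcyclohex-2-en-1-one; 11 2,3-bis(trimethylsilyloxy)buta-1,3-diene
Product: 12 (2R,3S,4S,4aR,8aS)-8a-bromo-4-(3,4-dimethoxyphenyl)-2,3-dimethyl-6,7-bis(trimethylsilyloxy)-3,4,4a,5,8,8a-hexahydronaphthalen-1(2H)-one (cis-fused)
Conditions: 11 (4 equiv), toluene, 120 °C, sealed tube, BHT (cat.)
Reagents that add atoms: none
Why: The reaction is a concerted, suprafacial normal-demand [4+2] cycloaddition in which the HOMO of the doubly silyloxy-substituted diene meets the LUMO of the enone, lowered further by the α-bromine; the closest known reaction type is the Diels–Alder addition of 2-halocycloalk-2-enones to silyloxy dienes, together with the use of 11 as a 1,2-dioxygenated four-carbon unit toward activated alkenes. The six-membered carbocycle that becomes ring A is closed by intermolecular cycloaddition, C4a–C5 and C8–C8a being formed in the same event. Suprafacial addition fixes the cis ring fusion (Br on C8a and H on C4a on one face), and the diene should approach C3 of 10 on the face opposite the C4 aryl group; both centers are transient, so a minor facial isomer converges on the same catechol in step 8. The diene is symmetrically substituted, so no regiochemical question arises. The selectivity that matters is chemoselectivity for cycloaddition over γ-enolisation at the aryl-bearing carbon and over silyl transfer or Mukaiyama–Michael pathways, which neutral thermal conditions without Lewis acid, excess diene and a radical inhibitor are meant to secure.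

Step 8
Reactants: 12 (2R,3S,4S,4aR,8aS)-8a-bromo-4-(3,4-dimethoxyphenyl)-2,3-dimethyl-6,7-bis(trimethylsilyloxy)-3,4,4a,5,8,8a-hexahydronaphthalen-1(2H)-one
Product: 14 (2R,3S,4R)-4-(3,4-dimethoxyphenyl)-6,7-dihydroxy-2,3-dimethyl-3,4-dihydronaphthalen-1(2H)-one, via bromo trione 13 (not isolated)
Conditions: Br2 (1.0 equiv), CH2Cl2, −78 °C; then Et3N (4 equiv), −78 °C → rt; HCl/MeOH work-up
Reagents that add atoms: none
Why: Bromine should convert the 1,2-bis(silyloxy)alkene into the 1,2-diketone with loss of two equivalents of TMSBr (the standard oxidation of acyloin-type enediol bis-silyl ethers), which supplies the two-electron oxidation that the enediol-level adduct still needs, and Et3N should then expel bromide from C8a by E1cB elimination through the C7 enolate and aromatise ring A by enolisation, erasing C4a and C8a while C2, C3 and C4 stay untouched.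

Step 9
Reactants: 14 (2R,3S,4R)-4-(3,4-dimethoxyphenyl)-6,7-dihydroxy-2,3-dimethyl-3,4-dihydronaphthalen-1(2H)-one
Product: 15 epischisandrone [(2R,3S,4R)-4-(3,4-dimethoxyphenyl)-7-hydroxy-6-methoxy-2,3-dimethyl-3,4-dihydronaphthalen-1(2H)-one]
Conditions: MeI (1.1 equiv), Li2CO3 (1.5 equiv), DMF, 45 °C
Reagents that add atoms: iodomethane, CI
Why: Williamson ether synthesis under weak-base control: the C6 hydroxyl, para to the C1 carbonyl, is markedly more acidic than the meta C7 hydroxyl, so Li2CO3 should form and methylate essentially only the C6 phenoxide, as in the 4-O-selective alkylation of 3,4-dihydroxyphenyl ketones.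

Compound list
1 | 4-(3,4-dimethoxyphenyl)cyclohexan-1-one | O=C1CCC(CC1)c1ccc(OC)c(OC)c1 | starting material
2 | (R)-[4-(3,4-dimethoxyphenyl)cyclohex-1-en-1-yl]oxy(trimethyl)silane | C[Si](C)(C)OC1=CC[C@H](c2ccc(OC)c(OC)c2)CC1 | intermediate
3 | (R)-4-(3,4-dimethoxyphenyl)cyclohex-2-en-1-one | O=C1C=C[C@H](c2ccc(OC)c(OC)c2)CC1 | intermediate
4 | lithium (3S,4R)-4-(3,4-dimethoxyphenyl)-3-methylcyclohex-1-en-1-olate | [Li]OC1=C[C@@H](C)[C@H](c2ccc(OC)c(OC)c2)CC1 | intermediate (not isolated)
5 | (2R,3S,4R)-4-(3,4-dimethoxyphenyl)-2,3-dimethylcyclohexan-1-one | O=C1[C@H](C)[C@@H](C)[C@H](c2ccc(OC)c(OC)c2)CC1 | intermediate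
6 | lithium (4R,5S,6R)-4-(3,4-dimethoxyphenyl)-5,6-dimethylcyclohex-1-en-1-olate | [Li]OC1=CC[C@@H](c2ccc(OC)c(OC)c2)[C@H](C)[C@H]1C | intermediate (not isolated)
7 | (4R,5S,6R)-4-(3,4-dimethoxyphenyl)-5,6-dimethylcyclohex-2-en-1-one | O=C1[C@H](C)[C@@H](C)[C@H](c2ccc(OC)c(OC)c2)C=C1 | intermediate
8 | (1R,3R,4S,5R,6R)-5-(3,4-dimethoxyphenyl)-3,4-dimethyl-7-oxabicyclo[4.1.0]heptan-2-one | O=C1[C@H](C)[C@@H](C)[C@H](c2ccc(OC)c(OC)c2)[C@H]3O[C@@H]13 | intermediate
9 | (2S,3R,4R,5S,6R)-2-bromo-4-(3,4-dimethoxyphenyl)-3-hydroxy-5,6-dimethylcyclohexan-1-one | O=C1[C@H](C)[C@@H](C)[C@H](c2ccc(OC)c(OC)c2)[C@@H](O)[C@@H]1Br | intermediate (not isolated)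
10 | (4S,5S,6R)-2-bromo-4-(3,4-dimethoxyphenyl)-5,6-dimethylcyclohex-2-en-1-one | O=C1[C@H](C)[C@@H](C)[C@H](c2ccc(OC)c(OC)c2)C=C1Br | intermediate
11 | 2,3-bis(trimethylsilyloxy)buta-1,3-diene | C=C(O[Si](C)(C)C)C(=C)O[Si](C)(C)C | starting material
12 | (2R,3S,4S,4aR,8aS)-8a-bromo-4-(3,4-dimethoxyphenyl)-2,3-dimethyl-6,7-bis(trimethylsilyloxy)-3,4,4a,5,8,8a-hexahydronaphthalen-1(2H)-one | O=C1[C@H](C)[C@@H](C)[C@H](c2ccc(OC)c(OC)c2)[C@H]2CC(O[Si](C)(C)C)=C(O[Si](C)(C)C)C[C@@]12Br | intermediate
13 | (2R,3S,4S,4aR,8aS)-8a-bromo-4-(3,4-dimethoxyphenyl)-2,3-dimethyl-3,4,4a,5,8,8a-hexahydronaphthalene-1,6,7(2H)-trione | O=C1[C@H](C)[C@@H](C)[C@H](c2ccc(OC)c(OC)c2)[C@H]2CC(=O)C(=O)C[C@@]12Br | intermediate (not isolated)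
14 | (2R,3S,4R)-4-(3,4-dimethoxyphenyl)-6,7-dihydroxy-2,3-dimethyl-3,4-dihydronaphthalen-1(2H)-one | Oc1cc2c(cc1O)C(=O)[C@H](C)[C@@H](C)[C@@H]2c1ccc(OC)c(OC)c1 | intermediate
15 | epischisandrone [(2R,3S,4R)-4-(3,4-dimethoxyphenyl)-7-hydroxy-6-methoxy-2,3-dimethyl-3,4-dihydronaphthalen-1(2H)-one] | COc1cc2c(cc1O)C(=O)[C@H](C)[C@@H](C)[C@@H]2c1ccc(OC)c(OC)c1 | target

Total step count: 9
Longest linear sequence: 9 steps (1 → 15); diene 11 is used as purchased.

Steps most likely to fail

Step 7. The cycloaddition may be outrun by thermal consumption of the diene (oligomerisation, silyl transfer) or by enolisation toward the aryl-bearing carbon. The cause would be that the trisubstituted dienophile, flanked by the C4 aryl group, reacts slowly with an acyclic diene that must first reach its s-cis conformer. The fallback sets out from 10 and returns to the route at 13. Bromoenone 10 is combined at moderate temperature with the conformationally locked diene 2,2-dimethyl-4,5-dimethylidene-1,3-dioxolane F1, obtained beforehand by twofold KOtBu-induced dehydrobromination of trans-4,5-bis(bromomethyl)-2,2-dimethyl-1,3-dioxolane. Its fixed cisoid geometry removes the conformational penalty, and the cycloadduct is the enediol acetonide F2. Aqueous HCl in THF should hydrolyse the dioxole ring to the acyloin F3, expected as a mixture of regioisomers and carbinol epimers. Dess–Martin periodinane should oxidise F3 to trione 13, and the Et3N stage of step 8 then gives 14.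

Step 8. Bromine may attack the dimethoxyphenyl ring if the addition overshoots the enediol ether, and the free catechol may be oxidised further by air while base is present. The fallback sets out from 12 and returns at 14, reversing the order of events and avoiding molecular bromine. DBU in toluene should remove HBr from 12 by E2 elimination across C8–C8a to give the dienone bis(silyl ether) F4. DDQ in CH2Cl2 at 0 °C should dehydrogenate this 1,3-cyclohexadiene (hydride loss from C5, proton loss from C4a) to the bis(trimethylsilyl) catechol ether F5. Catalytic HCl in methanol then unveils 14 under acidic, non-oxidising conditions.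

Step 9. Alkylation may not stop at one oxygen or may also occur at the C7 oxygen, giving mixtures of mono- and dimethyl ethers. The fallback sets out from 14 and returns at 15 through an acetate relay. Ac2O and pyridine give the diacetate F6. One equivalent of piperidine at 0 °C should cleave only the more electrophilic C6 acetate (the ester of the more acidic phenol, para to the carbonyl) to give the 7-monoacetate F7. Neutral Mitsunobu methylation (MeOH, PPh3, DIAD) of the free C6 hydroxyl gives the 7-acetoxy-6-methoxy ketone F8. K2CO3 in methanol then removes the remaining acetate to give 15.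

Further compounds
F1 | step 7 | 2,2-dimethyl-4,5-dimethylidene-1,3-dioxolane | C=C1OC(C)(C)OC1=C
F2 | step 7 | (2R,3S,4S,4aR,8aS)-8a-bromo-4-(3,4-dimethoxyphenyl)-6,7-(isopropylidenedioxy)-2,3-dimethyl-3,4,4a,5,8,8a-hexahydronaphthalen-1(2H)-one (enediol acetonide, cis-fused) | O=C1[C@H](C)[C@@H](C)[C@H](c2ccc(OC)c(OC)c2)[C@H]2CC3=C(OC(C)(C)O3)C[C@@]12Br
F3 | step 7 | (2R,3S,4S,4aR,8aS)-8a-bromo-4-(3,4-dimethoxyphenyl)-7-hydroxy-2,3-dimethyloctahydronaphthalene-1,6-dione (acyloin; C7 configuration undefined, 6-hydroxy-7-oxo isomer expected alongside) | O=C1[C@H](C)[C@@H](C)[C@H](c2ccc(OC)c(OC)c2)[C@H]2CC(=O)C(O)C[C@@]12Br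
F4 | step 8 | (2R,3S,4S,4aR)-4-(3,4-dimethoxyphenyl)-2,3-dimethyl-6,7-bis(trimethylsilyloxy)-3,4,4a,5-tetrahydronaphthalen-1(2H)-one | O=C1[C@H](C)[C@@H](C)[C@H](c2ccc(OC)c(OC)c2)[C@H]2CC(O[Si](C)(C)C)=C(O[Si](C)(C)C)C=C12
F5 | step 8 | (2R,3S,4R)-4-(3,4-dimethoxyphenyl)-2,3-dimethyl-6,7-bis(trimethylsilyloxy)-3,4-dihydronaphthalen-1(2H)-one | C[Si](C)(C)Oc1cc2c(cc1O[Si](C)(C)C)C(=O)[C@H](C)[C@@H](C)[C@@H]2c1ccc(OC)c(OC)c1
F6 | step 9 | (2R,3S,4R)-4-(3,4-dimethoxyphenyl)-2,3-dimethyl-1-oxo-1,2,3,4-tetrahydronaphthalene-6,7-diyl diacetate | CC(=O)Oc1cc2c(cc1OC(C)=O)C(=O)[C@H](C)[C@@H](C)[C@@H]2c1ccc(OC)c(OC)c1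
F7 | step 9 | (2R,3S,4R)-7-acetoxy-4-(3,4-dimethoxyphenyl)-6-hydroxy-2,3-dimethyl-3,4-dihydronaphthalen-1(2H)-one | Oc1cc2c(cc1OC(C)=O)C(=O)[C@H](C)[C@@H](C)[C@@H]2c1ccc(OC)c(OC)c1
F8 | step 9 | (2R,3S,4R)-7-acetoxy-4-(3,4-dimethoxyphenyl)-6-methoxy-2,3-dimethyl-3,4-dihydronaphthalen-1(2H)-one | COc1cc2c(cc1OC(C)=O)C(=O)[C@H](C)[C@@H](C)[C@@H]2c1ccc(OC)c(OC)c1
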